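**Retrosynthetic overview**
1. Sophoranone ⇒ sophoradin, its open-chain 2'-hydroxychalcone isomer, by disconnecting O1–C2 (asymmetric 6-endo oxa-Michael; sets the only stereocentre, C2 = S).
2. Sophoradin ⇒ 3-prenylresacetophenone + 4-hydroxy-3,5-diprenylbenzaldehyde by disconnecting Cα=Cβ (Claisen–Schmidt).
3. Ketone ⇒ 2,4-dihydroxyacetophenone + prenyl bromide; aldehyde ⇒ 3,5-dibromo-4-hydroxybenzaldehyde + prenyl-Bpin.
4. Ring order: both benzene rings are purchased; the pyranone ring is the only ring formed, in the last step, together with the stereocentre. No protecting groups.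

Assumption: the catalyst in Step 4 (cat-A) is prepared separately from tert-leucinol and is not counted as a route step; its sense of induction on this new substrate is not known, and the enantiomer that favours (2S) product is used.

**Route**

Step 1
Reactants: 1, 2,4-dihydroxyacetophenone; 2, prenyl bromide (1-bromo-3-methylbut-2-ene)
Product: 3, 1-[2,4-dihydroxy-3-(3-methylbut-2-en-1-yl)phenyl]ethan-1-one
Conditions: 2 (1.1 equiv), DBU (1.2 equiv), THF, 0 °C→rt; chromatography
Reagents that add atoms: prenyl bromide, CC(C)=CCBr
Why: Direct phenoxide C-alkylation of the non-chelated 4-OH system goes mainly to C3, the position between the two oxygens (known one-step C-prenylation of resacetophenone; modest yield, about 35% expected, with 5-C- and 4-O-prenyl isomers removed by chromatography, accepted for a first step on cheap materials).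

Step 2
Reactants: 4, 3,5-dibromo-4-hydroxybenzaldehyde; 5, prenylboronic acid pinacol ester (2 equiv incorporated)
Product: 6, 4-hydroxy-3,5-bis(3-methylbut-2-en-1-yl)benzaldehyde
Conditions: 5 (3 equiv), Pd-PEPPSI-IPent (4 mol%), 5 M aq KOH, THF, 70 °C; NH4Cl work-up
Reagents that add atoms: prenyl-Bpin, CC(C)=CCB1OC(C)(C)C(C)(C)O1
Why: Double Suzuki–Miyaura allylation, where the bulky NHC–Pd catalyst gives coupling at the α-carbon of the prenylboronate (linear prenyl, not reverse-prenyl) and the non-enolisable, phenoxide-deactivated aldehyde tolerates aqueous KOH.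

Step 3
Reactants: 3, 1-[2,4-dihydroxy-3-(3-methylbut-2-en-1-yl)phenyl]ethan-1-one; 6, 4-hydroxy-3,5-bis(3-methylbut-2-en-1-yl)benzaldehyde
Product: 7, sophoradin, (E)-1-[2,4-dihydroxy-3-(3-methylbut-2-en-1-yl)phenyl]-3-[4-hydroxy-3,5-bis(3-methylbut-2-en-1-yl)phenyl]prop-2-en-1-one
Conditions: 50% aq KOH, EtOH, Ar, rt→40 °C, 48–72 h; pour onto ice/1 M HCl to pH 5; recrystallise
Reagents that add atoms: none
Why: Claisen–Schmidt aldol condensation of the unprotected partners gives the (E)-enone after E1cB dehydration, with the product held open as its polyphenoxide in strong base and the prenyl groups inert to base; cold, mildly acidic work-up avoids chroman formation and racemic ring closure.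

Step 4
Reactants: 7, sophoradin
Product: 8, sophoranone, (2S)-7-hydroxy-2-[4-hydroxy-3,5-bis(3-methylbut-2-en-1-yl)phenyl]-8-(3-methylbut-2-en-1-yl)-2,3-dihydro-4H-chromen-4-one
Conditions: cat-A (10 mol%, using the enantiomer that gives the (2S) product), dry THF–toluene 1:1 (0.1 M), 20 °C, 24–72 h; quench with AcOH at about 90% conversion; silica chromatography, recrystallise to upgrade ee. cat-A is the bifunctional iminophosphorane–thiourea 1-[3,5-bis(trifluoromethyl)phenyl]-3-[3,3-dimethyl-1-{[tris(4-methoxyphenyl)-λ5-phosphanylidene]amino}butan-2-yl]thiourea, SMILES (configuration not encoded) COc1ccc(cc1)P(=NCC(NC(=S)Nc1cc(cc(c1)C(F)(F)F)C(F)(F)F)C(C)(C)C)(c1ccc(OC)cc1)c1ccc(OC)cc1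
Reagents that add atoms: none
Why: Proposed new method: enantioselective 6-endo-trig oxa-Michael cyclisation of an unactivated, fully unprotected, electron-rich 2'-hydroxychalcone by a chiral superbase/H-bond-donor catalyst, where the iminophosphorane is protonated at once by a substrate phenol to give a chiral iminophosphonium–thiourea/phenoxide ion pair (this self-buffering also prevents aza-Wittig reaction and limits base-mediated ring-opening), fast proton shuttling gives the 2'-phenoxide tautomer, the thiourea and P=N⁺–H donors replace the internal O–H···O=C bond and bind the developing enolate oxygen so that the phenoxide adds to one face of Cβ to set C2 as S, and the enolate is protonated at the non-stereogenic C3; ring closure is thermodynamically favoured for 6'-deoxychalcones, so ee should hold if the reaction is quenched before equilibration; the closest known reaction types are iminophosphorane-catalysed intramolecular oxa-Michael additions of alcohols to α,β-unsaturated esters and amides, and cinchona–thiourea oxa-Michael cyclisations of β-ketoester-activated chalcones to flavanones.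

**Compound list**
1 | 2,4-dihydroxyacetophenone | CC(=O)c1ccc(O)cc1O | starting material
2 | prenyl bromide (1-bromo-3-methylbut-2-ene) | CC(C)=CCBr | starting material
3 | 1-[2,4-dihydroxy-3-(3-methylbut-2-en-1-yl)phenyl]ethan-1-one | CC(=O)c1ccc(O)c(CC=C(C)C)c1O | intermediate
4 | 3,5-dibromo-4-hydroxybenzaldehyde | O=Cc1cc(Br)c(O)c(Br)c1 | starting material
5 | prenylboronic acid pinacol ester (4,4,5,5-tetramethyl-2-(3-methylbut-2-en-1-yl)-1,3,2-dioxaborolane) | CC(C)=CCB1OC(C)(C)C(C)(C)O1 | starting material
6 | 4-hydroxy-3,5-bis(3-methylbut-2-en-1-yl)benzaldehyde | CC(C)=CCc1cc(C=O)cc(CC=C(C)C)c1O | intermediate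
7 | sophoradin, (E)-2',4,4'-trihydroxy-3,3',5-triprenylchalcone | CC(C)=CCc1cc(/C=C/C(=O)c2ccc(O)c(CC=C(C)C)c2O)cc(CC=C(C)C)c1O | intermediate
8 | sophoranone, (2S)-7-hydroxy-8-prenyl-2-(4-hydroxy-3,5-diprenylphenyl)chroman-4-one | CC(C)=CCc1cc([C@@H]2CC(=O)c3ccc(O)c(CC=C(C)C)c3O2)cc(CC=C(C)C)c1O | target

**Step count**
Total steps: 4. Longest linear sequence: 3 (Steps 1, 3, 4).

**Three steps most likely to fail**
1. Step 4 (proposed new step). Risks: slow closure because the most acidic phenol (4'-OH) holds the charge away from the reacting 2'-oxygen; ee erosion through reversible ring-opening. Fallback (known chemistry): β-ketoester activation. MOM-protect the 4-OH of 3 and of 6, convert the ketone to its tert-butyl β-ketoester, and run a Knoevenagel condensation with the protected aldehyde. Cyclise the alkylidene β-ketoester with a quinine- or quinidine-derived thiourea (established for flavanones, including prenylated B-rings), then decarboxylate and remove MOM under mild acid.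
2. Step 3. Risk: the trianionic ketone and the phenoxide-deactivated aldehyde condense slowly and in low yield. Fallback: protected strategy. MOM-protect the 4-OH of 3 and of 6 (MOMCl, i-Pr2NEt), run the now-standard KOH/EtOH condensation, and remove MOM with dilute HCl/MeOH to reach 7.
3. Step 2. Risks: γ-coupling (reverse-prenyl) or protodebromination on the hindered bromophenoxide. Fallback: sigmatropic route from 4-hydroxybenzaldehyde. Carry out two rounds of Pd(0)-catalysed O-(1,1-dimethylallyl)ation with a 2-methylbut-3-en-2-yl carbonate followed by aromatic Claisen rearrangement, which delivers each ortho-prenyl group with unambiguous regiochemistry.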